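Everything rests on making ring B from a pyranone instead of coupling arenes at its crowded ether. In ring B, C4 bears the oxygen to ring C and is flanked by the hydroxyl-bearing C3 and C5, while C1 bears the oxygen to ring A. This pattern maps atom for atom onto a 4-aryloxy-6-(aryloxymethyl)pyran-2-one. Both ethers are therefore set by ordinary displacements on a dibromopyranone. Methoxide then opens the lactone, and the oxygen-substituted methylene carbanion closes on the released ester. This gives the C3–C4 bond, the benzene ring and both free hydroxyls in one isomerisation. The precursor is the permethylated pyranone with ring A on C4 and the C–D–E trimer on the C6 methylene.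

Key step: step 9

Remarks:
- Rings are lettered A to E from the 2,4,6-trihydroxyphenyl end. Ring B is numbered from the carbon that bears the ring A oxygen.
- ArCDE denotes 2-[3,4-dimethoxy-5-(3,4,5-trimethoxyphenoxy)phenoxy]-3,4,5-trimethoxyphenyl.
- The target has no stereocentre.
- Methyl is kept for all eleven spectator ethers because it cannot scramble in a methoxide medium.
- Assumption: the two bromobenzaldehydes and 2,4,6-trimethoxyphenol are taken as catalogue compounds.

Step 1
Reactants: 1 3,4,5-trimethoxyphenol; 2 3-bromo-4,5-dimethoxybenzaldehyde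
Product: 3 3,4-dimethoxy-5-(3,4,5-trimethoxyphenoxy)benzaldehyde
Conditions: CuI (10 mol %), N,N-dimethylglycine·HCl (30 mol %), Cs2CO3 (2 equiv), 1,4-dioxane, 100 °C, argon
Reagents that add atoms: none
Why: Ligand-accelerated Ullmann diaryl ether synthesis, in which an unhindered electron-rich phenoxide meets an aryl bromide with only one ortho methoxy group, and the non-enolisable aldehyde is inert to carbonate.

Step 2
Reactants: 3 3,4-dimethoxy-5-(3,4,5-trimethoxyphenoxy)benzaldehyde
Product: 5 3,4-dimethoxy-5-(3,4,5-trimethoxyphenoxy)phenol, via aryl formate 4 (not isolated)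
Conditions: mCPBA (1.3 equiv), CH2Cl2, 0 °C to rt; aq. Na2SO3/NaHCO3 wash; then K2CO3 (cat.), MeOH, rt
Reagents that add atoms: mCPBA (3-chloroperbenzoic acid), O=C(OO)c1cccc(Cl)c1
Why: Baeyer–Villiger oxidation of an electron-rich benzaldehyde, in which the para-methoxy-substituted aryl group migrates in preference to hydride, followed by base-catalysed transesterification of the formate to free the phenol.

Step 3
Reactants: 5 3,4-dimethoxy-5-(3,4,5-trimethoxyphenoxy)phenol; 6 2-bromo-3,4,5-trimethoxybenzaldehyde
Product: 7 2-[3,4-dimethoxy-5-(3,4,5-trimethoxyphenoxy)phenoxy]-3,4,5-trimethoxybenzaldehyde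
Conditions: CuI (20 mol %), picolinic acid (40 mol %), K3PO4 (2 equiv), DMSO, 100 °C, argon
Reagents that add atoms: none
Why: Ullmann diaryl ether synthesis in which the phenol has two free ortho positions and the doubly ortho-substituted bromide is activated by its ortho formyl group, the pairing long used for 2-bromo-3,4,5-trialkoxybenzoyl partners in gallate-derived diaryl ethers.

Step 4
Reactants: 7 2-[3,4-dimethoxy-5-(3,4,5-trimethoxyphenoxy)phenoxy]-3,4,5-trimethoxybenzaldehyde
Product: 9 ArCDE-OH (2-[3,4-dimethoxy-5-(3,4,5-trimethoxyphenoxy)phenoxy]-3,4,5-trimethoxyphenol), via aryl formate 8 (not isolated)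
Conditions: mCPBA (1.3 equiv), CH2Cl2, 0 °C to rt; aq. Na2SO3/NaHCO3 wash; then K2CO3 (cat.), MeOH, rt, argon
Reagents that add atoms: mCPBA (3-chloroperbenzoic acid), O=C(OO)c1cccc(Cl)c1
Why: Baeyer–Villiger oxidation again, with aryl migration secured by the ortho aryloxy and para methoxy donors, and mild methanolysis of the formate turns the former formyl carbon site into the ring C hydroxyl.

Step 5
Reactants: 10 4-hydroxy-6-methylpyran-2-one (triacetic acid lactone)
Product: 11 4-bromo-6-methylpyran-2-one
Conditions: P2O5 (2.5 equiv), n-Bu4NBr (1.2 equiv), toluene, 100 °C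
Reagents that add atoms: n-Bu4NBr (tetrabutylammonium bromide), CCCC[N+](CCCC)(CCCC)CCCC.[Br-]
Why: Dehydroxylative bromination of a vinylogous acid, in which P2O5 turns the C4 hydroxyl into a phosphate leaving group and bromide replaces it by addition–elimination, a standard preparation of this bromopyranone.

Step 6
Reactants: 11 4-bromo-6-methylpyran-2-one
Product: 12 4-bromo-6-(bromomethyl)pyran-2-one
Conditions: NBS (1.05 equiv), AIBN (5 mol %), PhCF3, 85 °C
Reagents that add atoms: NBS (N-bromosuccinimide), O=C1CCC(=O)N1Br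
Why: Wohl–Ziegler radical bromination of the allylic C6 methyl group, with the C4 bromine lowering ring nucleophilicity so that ionic bromination at C3 should not compete.

Step 7
Reactants: 9 ArCDE-OH; 12 4-bromo-6-(bromomethyl)pyran-2-one (1.2 equiv)
Product: 13 4-bromo-6-(ArCDE-oxymethyl)pyran-2-one
Conditions: K2CO3 (1.5 equiv), acetone, 0 °C to rt, argon
Reagents that add atoms: none
Why: Williamson ether synthesis (SN2), since the primary allylic bromide should react with a phenoxide at 0 °C well before the vinylic C4 bromide, whose addition–elimination normally needs warming, and keeping 9 as the limiting partner guards the C4–Br bond for the next step.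

Step 8
Reactants: 13 4-bromo-6-(ArCDE-oxymethyl)pyran-2-one; 14 2,4,6-trimethoxyphenol
Product: 15 4-(2,4,6-trimethoxyphenoxy)-6-(ArCDE-oxymethyl)pyran-2-one
Conditions: K2CO3 (1.5 equiv), MeCN (degassed), 50 °C, argon
Reagents that add atoms: none
Why: Addition–elimination (vinylogous acyl substitution) of a phenoxide at C4 of a 4-bromopyran-2-one, known for ortho-substituted phenols and helped here because C4 is flanked only by CH groups, while exclusion of air protects the oxidisable phenoxide.

Step 9
Reactants: 15 4-(2,4,6-trimethoxyphenoxy)-6-(ArCDE-oxymethyl)pyran-2-one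
Product: 18 2-(ArCDE-oxy)-5-(2,4,6-trimethoxyphenoxy)benzene-1,3-diol (undecamethyl ether of the target), via ring-opened enoate 16 (not isolated), via cyclohexenedione tautomer 17 (not isolated)
Conditions: NaOMe (6 equiv), MeOH (dry, degassed), 65 °C, raised to 100 °C in a sealed tube if conversion is slow, argon; then 1 M HCl, 0 °C
Reagents that add atoms: none
Why: Methoxide adds to the lactone carbonyl of 15 and the enol ester opens to the (E)-enoate 16, in which the new methyl ester and the ketone-bearing chain stay cis on the former C3=C4 double bond and so remain within bonding distance. Reversible enolisation of the ketone towards the oxygen-substituted methylene, made easier than in a plain methyl case by the inductive pull of the ring C oxygen and by sodium chelation between enolate and ether oxygens, gives the carbanion that attacks the ester in an intramolecular Claisen (Dieckmann-type) condensation, a 6-(enolendo)-exo-trig closure that forms the ring B C3–C4 bond. Loss of methoxide gives dione 17, and its enolisation to the resorcinol dianion is the thermodynamic sink that pulls relactonisation, enolisation at the more acidic central methylene and 1,6-addition, all of them reversible, towards 18, an isomer of 15 (C41H44O17). The closest known reaction is the alkoxide-induced recyclisation of 4-methoxy-6-methylpyran-2-one into 5-methoxyresorcinol, together with the Claisen-type conversion of 6-acylmethylpyranones into acylphloroglucinols. No stereocentre survives, since the single transient centre of 17 is erased by aromatisation. The selectivity needed is attack at the lactone carbonyl instead of addition–elimination at pyranone C4, and it is secured by the perpendicular 2,6-dimethoxyaryl ring, which holds a methoxy group over each face of C4, by the reluctance of the electron-rich aryloxide to leave, and by the opened chain resting as a non-electrophilic dienolate.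

Step 10
Reactants: 18 2-(ArCDE-oxy)-5-(2,4,6-trimethoxyphenoxy)benzene-1,3-diol
Product: 19 target CNP0154768.0
Conditions: BBr3 (25 equiv), CH2Cl2, −78 °C to rt, argon; then degassed H2O, 0 °C
Reagents that add atoms: none
Why: Lewis acid ether cleavage, in which BBr3 binds each methoxy oxygen and bromide removes the methyl group by SN2, whereas the four diaryl ether bonds offer no sp3 carbon and survive, and hydrolysis of the aryl borates releases the thirteen hydroxyls.

Compound list
1 | 3,4,5-trimethoxyphenol | COc1cc(O)cc(OC)c1OC | starting material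
2 | 3-bromo-4,5-dimethoxybenzaldehyde | COc1cc(C=O)cc(Br)c1OC | starting material
3 | 3,4-dimethoxy-5-(3,4,5-trimethoxyphenoxy)benzaldehyde | COc1cc(C=O)cc(Oc2cc(OC)c(OC)c(OC)c2)c1OC | intermediate
4 | 3,4-dimethoxy-5-(3,4,5-trimethoxyphenoxy)phenyl formate | COc1cc(OC=O)cc(Oc2cc(OC)c(OC)c(OC)c2)c1OC | intermediate
5 | 3,4-dimethoxy-5-(3,4,5-trimethoxyphenoxy)phenol | COc1cc(O)cc(Oc2cc(OC)c(OC)c(OC)c2)c1OC | intermediate
6 | 2-bromo-3,4,5-trimethoxybenzaldehyde | COc1cc(C=O)c(Br)c(OC)c1OC | starting material
7 | 2-[3,4-dimethoxy-5-(3,4,5-trimethoxyphenoxy)phenoxy]-3,4,5-trimethoxybenzaldehyde | O=Cc1cc(OC)c(OC)c(OC)c1Oc1cc(OC)c(OC)c(Oc2cc(OC)c(OC)c(OC)c2)c1 | intermediate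
8 | 2-[3,4-dimethoxy-5-(3,4,5-trimethoxyphenoxy)phenoxy]-3,4,5-trimethoxyphenyl formate | O=COc1cc(OC)c(OC)c(OC)c1Oc1cc(OC)c(OC)c(Oc2cc(OC)c(OC)c(OC)c2)c1 | intermediate
9 | 2-[3,4-dimethoxy-5-(3,4,5-trimethoxyphenoxy)phenoxy]-3,4,5-trimethoxyphenol (ArCDE-OH) | Oc1cc(OC)c(OC)c(OC)c1Oc1cc(OC)c(OC)c(Oc2cc(OC)c(OC)c(OC)c2)c1 | intermediate
10 | 4-hydroxy-6-methylpyran-2-one | Cc1cc(O)cc(=O)o1 | starting material
11 | 4-bromo-6-methylpyran-2-one | Cc1cc(Br)cc(=O)o1 | intermediate
12 | 4-bromo-6-(bromomethyl)pyran-2-one | BrCc1cc(Br)cc(=O)o1 | intermediate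
13 | 4-bromo-6-({2-[3,4-dimethoxy-5-(3,4,5-trimethoxyphenoxy)phenoxy]-3,4,5-trimethoxyphenoxy}methyl)pyran-2-one | O=c1cc(Br)cc(COc2cc(OC)c(OC)c(OC)c2Oc2cc(OC)c(OC)c(Oc3cc(OC)c(OC)c(OC)c3)c2)o1 | intermediate
14 | 2,4,6-trimethoxyphenol | COc1cc(OC)c(O)c(OC)c1 | starting material
15 | 4-(2,4,6-trimethoxyphenoxy)-6-({2-[3,4-dimethoxy-5-(3,4,5-trimethoxyphenoxy)phenoxy]-3,4,5-trimethoxyphenoxy}methyl)pyran-2-one | O=c1cc(Oc2c(OC)cc(OC)cc2OC)cc(COc2cc(OC)c(OC)c(OC)c2Oc2cc(OC)c(OC)c(Oc3cc(OC)c(OC)c(OC)c3)c2)o1 | intermediate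
16 | methyl (2E)-6-(ArCDE-oxy)-5-oxo-3-(2,4,6-trimethoxyphenoxy)hex-2-enoate | COC(=O)/C=C(/Oc1c(OC)cc(OC)cc1OC)CC(=O)COc1cc(OC)c(OC)c(OC)c1Oc1cc(OC)c(OC)c(Oc2cc(OC)c(OC)c(OC)c2)c1 | intermediate
17 | 2-(ArCDE-oxy)-5-(2,4,6-trimethoxyphenoxy)cyclohex-4-ene-1,3-dione (racemic; labile centre at C2, lost on enolisation) | O=C1C=C(Oc2c(OC)cc(OC)cc2OC)CC(=O)C1Oc1cc(OC)c(OC)c(OC)c1Oc1cc(OC)c(OC)c(Oc2cc(OC)c(OC)c(OC)c2)c1 | intermediate
18 | 2-{2-[3,4-dimethoxy-5-(3,4,5-trimethoxyphenoxy)phenoxy]-3,4,5-trimethoxyphenoxy}-5-(2,4,6-trimethoxyphenoxy)benzene-1,3-diol | COc1cc(OC)c(Oc2cc(O)c(Oc3cc(OC)c(OC)c(OC)c3Oc3cc(OC)c(OC)c(Oc4cc(OC)c(OC)c(OC)c4)c3)c(O)c2)c(OC)c1 | intermediate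
19 | 2-{2-[3,4-dihydroxy-5-(3,4,5-trihydroxyphenoxy)phenoxy]-3,4,5-trihydroxyphenoxy}-5-(2,4,6-trihydroxyphenoxy)benzene-1,3-diol (CNP0154768.0) | Oc1cc(O)c(Oc2cc(O)c(Oc3cc(O)c(O)c(O)c3Oc3cc(O)c(O)c(Oc4cc(O)c(O)c(O)c4)c3)c(O)c2)c(O)c1 | target

Total step count: 10. Longest linear sequence: 8 steps (1, 2, 3, 4, 7, 8, 9, 10). Steps 5 and 6 form the short pyranone branch.

Steps most likely to fail

Step 9. Three processes could defeat the closure. The ring A aryloxide may be exchanged for methoxide at pyranone C4 before the lactone opens. The opened chain may rest as its central enolate and merely relactonise on work-up. At the higher temperature it may fragment by retro-Claisen cleavage. The fallback sets out from 9 and comes back at 19. Ring B is brought in as a ready-made arene and both of its ethers are made by copper catalysis. Ullmann coupling of 9 with commercial 4-bromo-3,5-dimethoxybenzaldehyde (CuI, picolinic acid, K3PO4, DMSO, 110 °C; the bromide is activated by its para formyl group) should give 4-(ArCDE-oxy)-3,5-dimethoxybenzaldehyde F1. Baeyer–Villiger oxidation with mCPBA leads through 4-(ArCDE-oxy)-3,5-dimethoxyphenyl formate F2 and, after methanolysis, to 4-(ArCDE-oxy)-3,5-dimethoxyphenol F3. Its unhindered hydroxyl is coupled with 2-iodo-1,3,5-trimethoxybenzene under the same copper conditions to give the tridecamethyl ether of the target F4. BBr3 as in step 10 then cleaves all thirteen methyl ethers to 19.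

Step 7. Site selectivity may erode. The phenoxide of 9 may attack C4 in competition with the bromomethyl group, which leads to regioisomeric or doubly substituted material. The fallback sets out from 9 and comes back at 13. The pyranone is built around the ether that is already in place, so only one electrophilic site ever exists. Alkylation of 9 with 2-chloro-N-methoxy-N-methylacetamide (K2CO3, DMF, 60 °C) should give 2-(ArCDE-oxy)-N-methoxy-N-methylacetamide F5. The lithium dienolate of 2,2,6-trimethyl-1,3-dioxin-4-one (LiN(SiMe3)2, THF, −78 °C) is acylated at its γ-carbon to give 6-[3-(ArCDE-oxy)-2-oxopropyl]-2,2-dimethyl-1,3-dioxin-4-one F6. Heating in toluene at 110 °C expels acetone, and the acylketene is trapped by the enol oxygen to give 4-hydroxy-6-(ArCDE-oxymethyl)pyran-2-one F7. P2O5 and n-Bu4NBr as in step 5 convert F7 into 13.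

Step 10. Partly borylated intermediates may precipitate and leave some methyl ethers uncleaved. The free polyphenol may also oxidise in air during aqueous isolation. The fallback sets out from 18 and comes back at 19, and follows a derivatise, purify and release sequence. The crude BBr3 product is not purified but acetylated at once (Ac2O, pyridine, rt) to the tridecaacetate of the target F8. This ester is air-stable and can be chromatographed on silica and separated from under-cleaved material. Acid-catalysed methanolysis (a little AcCl in degassed MeOH, rt, argon) then releases 19 beside volatile by-products only.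

Further compounds
F1 | step 9 | 4-(ArCDE-oxy)-3,5-dimethoxybenzaldehyde | O=Cc1cc(OC)c(Oc2cc(OC)c(OC)c(OC)c2Oc2cc(OC)c(OC)c(Oc3cc(OC)c(OC)c(OC)c3)c2)c(OC)c1
F2 | step 9 | 4-(ArCDE-oxy)-3,5-dimethoxyphenyl formate | O=COc1cc(OC)c(Oc2cc(OC)c(OC)c(OC)c2Oc2cc(OC)c(OC)c(Oc3cc(OC)c(OC)c(OC)c3)c2)c(OC)c1
F3 | step 9 | 4-(ArCDE-oxy)-3,5-dimethoxyphenol | Oc1cc(OC)c(Oc2cc(OC)c(OC)c(OC)c2Oc2cc(OC)c(OC)c(Oc3cc(OC)c(OC)c(OC)c3)c2)c(OC)c1
F4 | step 9 | tridecamethyl ether of the target | COc1cc(OC)c(Oc2cc(OC)c(Oc3cc(OC)c(OC)c(OC)c3Oc3cc(OC)c(OC)c(Oc4cc(OC)c(OC)c(OC)c4)c3)c(OC)c2)c(OC)c1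
F5 | step 7 | 2-(ArCDE-oxy)-N-methoxy-N-methylacetamide | CON(C)C(=O)COc1cc(OC)c(OC)c(OC)c1Oc1cc(OC)c(OC)c(Oc2cc(OC)c(OC)c(OC)c2)c1
F6 | step 7 | 6-[3-(ArCDE-oxy)-2-oxopropyl]-2,2-dimethyl-1,3-dioxin-4-one | CC1(C)OC(=O)C=C(CC(=O)COc2cc(OC)c(OC)c(OC)c2Oc2cc(OC)c(OC)c(Oc3cc(OC)c(OC)c(OC)c3)c2)O1
F7 | step 7 | 4-hydroxy-6-(ArCDE-oxymethyl)pyran-2-one | O=c1cc(O)cc(COc2cc(OC)c(OC)c(OC)c2Oc2cc(OC)c(OC)c(Oc3cc(OC)c(OC)c(OC)c3)c2)o1
F8 | step 10 | tridecaacetate of the target | CC(=O)Oc1cc(OC(C)=O)c(Oc2cc(OC(C)=O)c(Oc3cc(OC(C)=O)c(OC(C)=O)c(OC(C)=O)c3Oc3cc(OC(C)=O)c(OC(C)=O)c(Oc4cc(OC(C)=O)c(OC(C)=O)c(OC(C)=O)c4)c3)c(OC(C)=O)c2)c(OC(C)=O)c1
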